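**Retrosynthetic overview**
1. The target is two identical gigantol-type bibenzyl units joined by one CH2. That bridge is made by adding an aryllithium 14 (ortho-lithiation of 10 between OMe and OMOM) to aldehyde 13, then deoxygenating the diarylmethanol 15 and removing four MOM groups.
2. Both halves come from one bibenzyl-2-carboxylic acid 9: protodecarboxylation gives 10, and ester/alcohol/aldehyde adjustment gives 13, whose former carboxyl carbon becomes the bridging CH2.
3. Key C–C bond: the ArCH2–CH2Ar bond of 9, formed by intermolecular (vinylogous) aldol addition of the laterally lithiated orsellinate ester 5 to O-MOM-vanillin 2. The aldolate lactonises to dihydroisocoumarin 8, and hydrogenolysis of its benzylic C–O bond gives 9.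
4. All four benzene rings are bought (vanillin, methyl orsellinate). The only ring formed is the transient δ-lactone of 8 (step 4), reopened in step 5.

Assumption: the target has no stereocentre, so there is no enantiomer to control; the two transient stereocentres (C3 of 8, carbinol carbon of 15) are made racemic and erased. Acid 9 is divided between step 6 (about 55 %) and step 7 (about 45 %).

**Route**

Step 1
Reactants: 1 vanillin (4-hydroxy-3-methoxybenzaldehyde)
Product: 2 3-methoxy-4-(methoxymethoxy)benzaldehyde
Conditions: MOMCl (1.3 equiv), i-Pr2NEt (1.6 equiv), CH2Cl2, 0 °C → rt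
Reagents that add atoms: chloromethyl methyl ether (MOMCl), COCCl
Why: O-alkylation of the phenol (MOM protection, Williamson type) gives an acetal that survives the later base, hydride, organolithium and hydrogenation steps, and the aldehyde is untouched.

Step 2
Reactants: 3 methyl orsellinate (methyl 2,4-dihydroxy-6-methylbenzoate)
Product: 4 methyl 2-hydroxy-4-(methoxymethoxy)-6-methylbenzoate
Conditions: MOMCl (1.1 equiv), i-Pr2NEt (1.3 equiv), CH2Cl2, 0 °C → rt
Reagents that add atoms: chloromethyl methyl ether (MOMCl), COCCl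
Why: Regioselective MOM protection, because the 2-OH is tied up in a hydrogen bond to the ester carbonyl and only the free, more acidic 4-OH is alkylated.

Step 3
Reactants: 4 methyl 2-hydroxy-4-(methoxymethoxy)-6-methylbenzoate
Product: 5 methyl 2-methoxy-4-(methoxymethoxy)-6-methylbenzoate
Conditions: MeI (3 equiv), K2CO3 (3 equiv), DMF, 50 °C
Reagents that add atoms: iodomethane, CI
Why: Williamson O-methylation of the chelated phenol under forcing polar-aprotic conditions installs the methoxy group that ends up ortho to the bridge (ring C) or ortho to the lithiation site (ring B).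

Step 4
Reactants: 5 methyl 2-methoxy-4-(methoxymethoxy)-6-methylbenzoate; 2 3-methoxy-4-(methoxymethoxy)benzaldehyde
Product: 8 (±)-8-methoxy-6-(methoxymethoxy)-3-[3-methoxy-4-(methoxymethoxy)phenyl]-3,4-dihydro-1H-isochromen-1-one, via lithiated toluate 6 (not isolated), via lithium aldolate 7 (not isolated)
Conditions: LDA (1.1 equiv), THF, −78 °C, 30 min; then 2 (1.1 equiv), −78 → 0 °C; aq NH4Cl
Reagents that add atoms: none
Why: Lateral lithiation of the o-toluate gives an ester dienolate that undergoes an intermolecular vinylogous aldol addition to the non-enolisable aldehyde, and lactonisation of the aldolate onto the neighbouring ester drives the equilibrium; the new C3 stereocentre is racemic and is removed in step 5.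

Step 5
Reactants: 8 (±)-8-methoxy-6-(methoxymethoxy)-3-[3-methoxy-4-(methoxymethoxy)phenyl]-3,4-dihydro-1H-isochromen-1-one
Product: 9 2-methoxy-4-(methoxymethoxy)-6-{2-[3-methoxy-4-(methoxymethoxy)phenyl]ethyl}benzoic acid
Conditions: H2 (3 atm), 10 % Pd/C, Et3N (1.5 equiv), EtOAc–EtOH, rt → 40 °C; cold aq citric acid work-up
Reagents that add atoms: none
Why: Catalytic hydrogenolysis of the p-alkoxybenzylic ester C–O bond (benzyl-ester type, not inhibited by amine) opens the lactone to the bibenzyl acid and erases the stereocentre, while Et3N buffers the medium so the MOM ethers survive.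

Step 6
Reactants: 9 2-methoxy-4-(methoxymethoxy)-6-{2-[3-methoxy-4-(methoxymethoxy)phenyl]ethyl}benzoic acid
Product: 10 1-methoxy-3-(methoxymethoxy)-5-{2-[3-methoxy-4-(methoxymethoxy)phenyl]ethyl}benzene (bis-MOM gigantol)
Conditions: Cu2O (10 mol %), 1,10-phenanthroline (20 mol %), NMP–quinoline 3:1, 170 °C, Ar
Reagents that add atoms: none
Why: Copper-catalysed protodecarboxylation works best on di-ortho-substituted, ortho-alkoxy benzoic acids such as 9, and the basic medium leaves the MOM acetals intact.

Step 7
Reactants: 9 2-methoxy-4-(methoxymethoxy)-6-{2-[3-methoxy-4-(methoxymethoxy)phenyl]ethyl}benzoic acid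
Product: 11 methyl 2-methoxy-4-(methoxymethoxy)-6-{2-[3-methoxy-4-(methoxymethoxy)phenyl]ethyl}benzoate
Conditions: MeI (2 equiv), K2CO3 (2 equiv), DMF, rt
Reagents that add atoms: iodomethane, CI
Why: Esterification by SN2 alkylation of the carboxylate is insensitive to the di-ortho hindrance that would block Fischer esterification and needs no acid.

Step 8
Reactants: 11 methyl 2-methoxy-4-(methoxymethoxy)-6-{2-[3-methoxy-4-(methoxymethoxy)phenyl]ethyl}benzoate
Product: 12 [2-methoxy-4-(methoxymethoxy)-6-{2-[3-methoxy-4-(methoxymethoxy)phenyl]ethyl}phenyl]methanol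
Conditions: LiAlH4 (1.5 equiv), THF, 0 → 50 °C; Fieser work-up (H2O, aq NaOH, H2O)
Reagents that add atoms: none
Why: Hydride reduction of the ester to the primary alcohol leaves all ethers and acetals untouched, and the basic work-up avoids ionising the electron-rich benzylic alcohol.

Step 9
Reactants: 12 [2-methoxy-4-(methoxymethoxy)-6-{2-[3-methoxy-4-(methoxymethoxy)phenyl]ethyl}phenyl]methanol
Product: 13 2-methoxy-4-(methoxymethoxy)-6-{2-[3-methoxy-4-(methoxymethoxy)phenyl]ethyl}benzaldehyde
Conditions: activated MnO2 (15 equiv), CH2Cl2, rt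
Reagents that add atoms: none
Why: MnO2 oxidation is selective for the activated benzylic alcohol, stops at the aldehyde and is neutral.

Step 10
Reactants: 10 1-methoxy-3-(methoxymethoxy)-5-{2-[3-methoxy-4-(methoxymethoxy)phenyl]ethyl}benzene (1.2 equiv); 13 2-methoxy-4-(methoxymethoxy)-6-{2-[3-methoxy-4-(methoxymethoxy)phenyl]ethyl}benzaldehyde
Product: 15 (±)-[2-methoxy-6-(methoxymethoxy)-4-{2-[3-methoxy-4-(methoxymethoxy)phenyl]ethyl}phenyl][2-methoxy-4-(methoxymethoxy)-6-{2-[3-methoxy-4-(methoxymethoxy)phenyl]ethyl}phenyl]methanol, via aryllithium 14 (not isolated)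
Conditions: n-BuLi (1.2 equiv), THF, 0 °C, 1 h; then 13, −78 → 0 °C; aq NH4Cl
Reagents that add atoms: none
Why: Directed ortho-metalation occurs at the one position flanked by both OMe and OMOM (cooperative directing groups, much faster than the singly activated sites of the other ring) and the aryllithium adds 1,2 to the non-enolisable aldehyde; the carbinol stereocentre is racemic and is removed in step 11.

Step 11
Reactants: 15 the (±)-diarylmethanol
Product: 16 2-{[2-methoxy-4-(methoxymethoxy)-6-{2-[3-methoxy-4-(methoxymethoxy)phenyl]ethyl}phenyl]methyl}-1-methoxy-3-(methoxymethoxy)-5-{2-[3-methoxy-4-(methoxymethoxy)phenyl]ethyl}benzene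
Conditions: Et3SiH (5 equiv), TFA (3 equiv), CH2Cl2, −40 → −10 °C, 20 min; cold aq NaHCO3
Reagents that add atoms: none
Why: Ionic hydrogenation, in which the doubly benzylic alcohol ionises to a cation stabilised by four ortho/para oxygen donors and is captured by silane hydride faster than it can cyclise; the low temperature and limited acid spare the MOM ethers, and any partial MOM loss converges in step 12.

Step 12
Reactants: 16 the tetra-MOM diarylmethane
Product: 17 2-{[4-hydroxy-2-methoxy-6-[2-(4-hydroxy-3-methoxyphenyl)ethyl]phenyl]methyl}-5-[2-(4-hydroxy-3-methoxyphenyl)ethyl]-3-methoxyphenol (target CNP0079000.0)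
Conditions: 3 M aq HCl, MeOH–THF, 40 °C, Ar
Reagents that add atoms: none
Why: Acid-catalysed acetal methanolysis removes all four MOM groups while the aryl methyl ethers and the diarylmethane stay intact, and the formaldehyde leaves as dimethoxymethane instead of alkylating the phenols.

**Compound list**
1 | vanillin (4-hydroxy-3-methoxybenzaldehyde) | COc1cc(C=O)ccc1O | starting material
2 | 3-methoxy-4-(methoxymethoxy)benzaldehyde | COCOc1ccc(C=O)cc1OC | intermediate
3 | methyl orsellinate (methyl 2,4-dihydroxy-6-methylbenzoate) | COC(=O)c1c(C)cc(O)cc1O | starting material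
4 | methyl 2-hydroxy-4-(methoxymethoxy)-6-methylbenzoate | COC(=O)c1c(C)cc(OCOC)cc1O | intermediate
5 | methyl 2-methoxy-4-(methoxymethoxy)-6-methylbenzoate | COC(=O)c1c(C)cc(OCOC)cc1OC | intermediate
6 | lithiated toluate, methyl 2-(lithiomethyl)-6-methoxy-4-(methoxymethoxy)benzoate | [Li]Cc1cc(OCOC)cc(OC)c1C(=O)OC | intermediate (not isolated)
7 | lithium aldolate, racemic methyl 2-{2-(lithiooxy)-2-[3-methoxy-4-(methoxymethoxy)phenyl]ethyl}-6-methoxy-4-(methoxymethoxy)benzoate | COC(=O)c1c(CC(O[Li])c2ccc(OCOC)c(OC)c2)cc(OCOC)cc1OC | intermediate (not isolated)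
8 | (±)-8-methoxy-6-(methoxymethoxy)-3-[3-methoxy-4-(methoxymethoxy)phenyl]-3,4-dihydro-1H-isochromen-1-one | O=C1OC(c2ccc(OCOC)c(OC)c2)Cc2cc(OCOC)cc(OC)c12 | intermediate
9 | 2-methoxy-4-(methoxymethoxy)-6-{2-[3-methoxy-4-(methoxymethoxy)phenyl]ethyl}benzoic acid | COCOc1cc(OC)c(C(=O)O)c(CCc2ccc(OCOC)c(OC)c2)c1 | intermediate
10 | 1-methoxy-3-(methoxymethoxy)-5-{2-[3-methoxy-4-(methoxymethoxy)phenyl]ethyl}benzene | COCOc1cc(OC)cc(CCc2ccc(OCOC)c(OC)c2)c1 | intermediate
11 | methyl 2-methoxy-4-(methoxymethoxy)-6-{2-[3-methoxy-4-(methoxymethoxy)phenyl]ethyl}benzoate | COCOc1cc(OC)c(C(=O)OC)c(CCc2ccc(OCOC)c(OC)c2)c1 | intermediate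
12 | [2-methoxy-4-(methoxymethoxy)-6-{2-[3-methoxy-4-(methoxymethoxy)phenyl]ethyl}phenyl]methanol | COCOc1cc(OC)c(CO)c(CCc2ccc(OCOC)c(OC)c2)c1 | intermediate
13 | 2-methoxy-4-(methoxymethoxy)-6-{2-[3-methoxy-4-(methoxymethoxy)phenyl]ethyl}benzaldehyde | COCOc1cc(OC)c(C=O)c(CCc2ccc(OCOC)c(OC)c2)c1 | intermediate
14 | aryllithium, [2-methoxy-6-(methoxymethoxy)-4-{2-[3-methoxy-4-(methoxymethoxy)phenyl]ethyl}phenyl]lithium | [Li]c1c(OC)cc(CCc2ccc(OCOC)c(OC)c2)cc1OCOC | intermediate (not isolated)
15 | (±)-diarylmethanol (name as in step 10) | COCOc1cc(OC)c(C(O)c2c(OC)cc(CCc3ccc(OCOC)c(OC)c3)cc2OCOC)c(CCc2ccc(OCOC)c(OC)c2)c1 | intermediate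
16 | tetra-MOM diarylmethane (name as in step 11) | COCOc1cc(OC)c(Cc2c(OC)cc(CCc3ccc(OCOC)c(OC)c3)cc2OCOC)c(CCc2ccc(OCOC)c(OC)c2)c1 | intermediate
17 | 2-{[4-hydroxy-2-methoxy-6-[2-(4-hydroxy-3-methoxyphenyl)ethyl]phenyl]methyl}-5-[2-(4-hydroxy-3-methoxyphenyl)ethyl]-3-methoxyphenol | COc1cc(CCc2cc(O)c(Cc3c(CCc4ccc(O)c(OC)c4)cc(O)cc3OC)c(OC)c2)ccc1O | target

**Totals**
Total steps: 12. Longest linear sequence: 10 steps (3 → 4 → 5 → 8 → 9 → 11 → 12 → 13 → 15 → 16 → 17).

**Three steps most likely to fail**

Step 6 (protodecarboxylation at 170 °C; incomplete conversion or thermal loss of MOM). The fallback sets out from aldehyde 13 and comes back at 10. Instead of decarboxylating the acid, the formyl group of 13 is excised by Tsuji–Wilkinson decarbonylation (stoichiometric RhCl(PPh3)3, xylene, reflux). The C–H bond formed is exactly the one required in 10, all protecting groups are untouched, and no new compound arises (F0). All of 9 is then taken through steps 7–9 and 13 is divided instead.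

Step 11 (ionic deoxygenation; the acid may strip MOM groups unevenly or the benzhydryl cation may cyclise onto the tethered guaiacyl ring). The fallback sets out from 15 and comes back at 16. It replaces the cationic pathway by a radical Barton–McCombie deoxygenation. The alkoxide of 15 (NaH, THF) is trapped with CS2 and then MeI to give O-{[2-methoxy-6-(methoxymethoxy)-4-{2-[3-methoxy-4-(methoxymethoxy)phenyl]ethyl}phenyl][2-methoxy-4-(methoxymethoxy)-6-{2-[3-methoxy-4-(methoxymethoxy)phenyl]ethyl}phenyl]methyl} S-methyl carbonodithioate F2; there is no β-hydrogen, so Chugaev elimination is impossible. Bu3SnH with AIBN in toluene at 90 °C then gives the stabilised benzhydryl radical, which abstracts hydrogen to give 16 under neutral conditions.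

Step 5 (hydrogenolysis of the lactone C–O bond may stall under the buffered, non-acidic conditions needed for the MOM groups). The fallback sets out from 8 and comes back at 9. It opens the lactone by elimination instead of hydrogenolysis. t-BuOK (2.5 equiv, THF, 0 °C → rt) deprotonates C4, the same toluate-type benzylic position used in step 4, and E1cB expulsion of the carboxylate gives (E)-2-methoxy-4-(methoxymethoxy)-6-{2-[3-methoxy-4-(methoxymethoxy)phenyl]ethenyl}benzoic acid F1. Simple alkene hydrogenation (H2 1 atm, Pd/C, EtOAc, Et3N) then gives 9.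

Further compounds
F1 | step 5 | (E)-2-methoxy-4-(methoxymethoxy)-6-{2-[3-methoxy-4-(methoxymethoxy)phenyl]ethenyl}benzoic acid | COCOc1cc(OC)c(C(=O)O)c(/C=C/c2ccc(OCOC)c(OC)c2)c1
F0 | step 6 | none | none
F2 | step 11 | O-{[2-methoxy-6-(methoxymethoxy)-4-{2-[3-methoxy-4-(methoxymethoxy)phenyl]ethyl}phenyl][2-methoxy-4-(methoxymethoxy)-6-{2-[3-methoxy-4-(methoxymethoxy)phenyl]ethyl}phenyl]methyl} S-methyl carbonodithioate | COCOc1cc(OC)c(C(OC(=S)SC)c2c(OC)cc(CCc3ccc(OCOC)c(OC)c3)cc2OCOC)c(CCc2ccc(OCOC)c(OC)c2)c1
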